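**Retrosynthetic overview**
1. Last disconnection: the lactone C3–O bond of ring B. The target comes from an open 2-(alk-1-enyl)-4,6-dimethoxybenzoic acid by enantioselective intramolecular hydro-acyloxylation, which closes ring B and sets C3 (S) in the final step.
2. The carboxyl group comes from an aryl bromide (bromine–lithium exchange, then CO2).
3. The styrenyl C=C comes from cross-metathesis of a 2-bromo-3,5-dimethoxystyrene with a C15 terminal alkenol.
4. The styrene comes from the corresponding benzaldehyde (Wittig). The alkenol, carrying the (S)-carbinol, comes from (S)-propylene oxide and dodec-11-en-1-ylmagnesium bromide (chiral pool).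
5. Ring order: benzene ring A is bought intact; lactone ring B is the only ring made, and it is made last. No protecting groups are used.

Assumption 1: the sense of induction of the new step 5 cannot be predicted with certainty. The (R,R)-antipode of the cobalt salen complex C36H52CoN2O2 is written and taken to give 3S; if a pilot run shows the opposite sense, the (S,S)-antipode is used with nothing else changed.
Assumption 2: 12-bromododec-1-ene and 2-bromo-3,5-dimethoxybenzaldehyde are taken as catalogue compounds.

**Step 1**
Reactants: 1 12-bromododec-1-ene; 2 (S)-propylene oxide [(2S)-2-methyloxirane]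
Product: 4 (2S)-pentadec-14-en-2-ol, via dodec-11-en-1-ylmagnesium bromide 3 (not isolated)
Conditions: Mg, THF, 40 °C; then CuI (10 mol %), 2 (0.8 equiv), THF, −30 → 0 °C; 1 M HCl
Reagents that add atoms: none
Why: Copper-catalysed Grignard opening of a terminal epoxide is an SN2 attack at the unsubstituted CH2, so the stereocentre of 2 is not touched and is carried into 4 as (S).

**Step 2**
Reactants: 5 2-bromo-3,5-dimethoxybenzaldehyde
Product: 6 2-bromo-1-ethenyl-3,5-dimethoxybenzene
Conditions: Ph3PCH3Br (1.3 equiv), KOtBu (1.25 equiv), THF, 0 °C → rt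
Reagents that add atoms: methyltriphenylphosphonium bromide, C[P+](c1ccccc1)(c1ccccc1)c1ccccc1.[Br-]
Why: Wittig methylenation of an aromatic aldehyde with a non-stabilised ylide is reliable, and the aryl bromide and methyl ethers are inert to it.

**Step 3**
Reactants: 6 2-bromo-1-ethenyl-3,5-dimethoxybenzene; 4 (2S)-pentadec-14-en-2-ol (1.5 equiv)
Product: 7 (2S,14E)-15-(2-bromo-3,5-dimethoxyphenyl)pentadec-14-en-2-ol
Conditions: second-generation Hoveyda–Grubbs catalyst RuCl2(H2IMes)(=CH-C6H4-2-OiPr), C31H38Cl2N2ORu (4 mol %), CH2Cl2, 40 °C, Ar sparge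
Reagents that add atoms: none
Why: Olefin cross-metathesis of a terminal aliphatic alkene with an ortho-substituted styrene is E-selective and driven by loss of ethene; the homodimer of 4 remains a competent partner, the free OH and ArBr are tolerated, and no stereocentre is touched.

**Step 4**
Reactants: 7 (2S,14E)-15-(2-bromo-3,5-dimethoxyphenyl)pentadec-14-en-2-ol
Product: 9 2-[(1E,14S)-14-hydroxypentadec-1-en-1-yl]-4,6-dimethoxybenzoic acid, via aryllithium lithium alkoxide 8 (not isolated)
Conditions: n-BuLi (2.1 equiv), THF, −78 °C, 15 min; CO2 (dry gas), −78 → 0 °C; 1 M HCl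
Reagents that add atoms: carbon dioxide, O=C=O
Why: Bromine–lithium exchange followed by carboxylation of the aryllithium; the first equivalent of n-BuLi is consumed by the O–H, exchange at −78 °C is far faster than addition to a β-alkylstyrene, and the alkyl carbonate formed on the alkoxide reverts to the alcohol on acidification.

**Step 5**
Reactants: 9 2-[(1E,14S)-14-hydroxypentadec-1-en-1-yl]-4,6-dimethoxybenzoic acid
Product: 10 (3S)-3-[(13S)-13-hydroxytetradecyl]-5,7-dimethoxy-2-benzofuran-1(3H)-one
Conditions: (R,R)-[N,N'-bis(3,5-di-tert-butylsalicylidene)cyclohexane-1,2-diaminato]cobalt, C36H52CoN2O2 (5 mol %), N-fluoro-2,4,6-trimethylpyridinium triflate (1.3 equiv), PhSiH3 (1.2 equiv), PhCF3/acetone 4:1, 0.05 M, −20 °C, Ar; then 1 M HCl/THF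
Reagents that add atoms: none
Why: Proposed new method: an enantioselective hydrogen-atom-transfer/radical-polar-crossover hydrolactonisation that forms the C3–O bond and ring B. The divalent cobalt salen complex C36H52CoN2O2, the N–F oxidant and PhSiH3 give a hydride of trivalent cobalt, which transfers H• to the β-carbon of the styrene (either alkene geometry gives the same planar benzylic radical). The radical is captured as a benzylic alkyl complex of trivalent cobalt, oxidised to the tetravalent cobalt alkyl, and displaced 5-exo with inversion by the ortho carboxylic acid. The two diastereomeric benzyl–cobalt species interconvert by reversible Co–C homolysis, so the chiral salen pocket selects the one that lactonises faster and sets C3 as S. The two meta OMe groups and the ortho carboxyl disfavour a free benzylic cation and hence a racemic SN1 path, and the remote OH cannot compete with 5-ring closure at this dilution. The closest known reaction type is cobalt-salen Mukaiyama-type hydroalkoxylation and hydro-acyloxylation of alkenes, enantioselective for alkenols; it has not been shown for 2-alkenylbenzoic acids giving 3-alkylphthalides with a secondary benzylic C–O stereocentre.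

**Compound list**
1 | 12-bromododec-1-ene | C=CCCCCCCCCCCBr | starting material
2 | (S)-propylene oxide, (2S)-2-methyloxirane | C[C@H]1CO1 | starting material
3 | dodec-11-en-1-ylmagnesium bromide | C=CCCCCCCCCCC[Mg]Br | intermediate
4 | (2S)-pentadec-14-en-2-ol | C[C@H](O)CCCCCCCCCCCC=C | intermediate
5 | 2-bromo-3,5-dimethoxybenzaldehyde | COc1cc(OC)c(Br)c(C=O)c1 | starting material
6 | 2-bromo-1-ethenyl-3,5-dimethoxybenzene | COc1cc(OC)c(Br)c(C=C)c1 | intermediate
7 | (2S,14E)-15-(2-bromo-3,5-dimethoxyphenyl)pentadec-14-en-2-ol | COc1cc(OC)c(Br)c(/C=C/CCCCCCCCCCC[C@H](C)O)c1 | intermediate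
8 | lithium (2S,14E)-15-(2-lithio-3,5-dimethoxyphenyl)pentadec-14-en-2-olate | COc1cc(OC)c([Li])c(/C=C/CCCCCCCCCCC[C@H](C)O[Li])c1 | intermediate
9 | 2-[(1E,14S)-14-hydroxypentadec-1-en-1-yl]-4,6-dimethoxybenzoic acid | COc1cc(OC)c(C(=O)O)c(/C=C/CCCCCCCCCCC[C@H](C)O)c1 | intermediate
10 | (3S)-3-[(13S)-13-hydroxytetradecyl]-5,7-dimethoxy-2-benzofuran-1(3H)-one | COc1cc(OC)c2c(c1)[C@H](CCCCCCCCCCCC[C@H](C)O)OC2=O | target

**Totals**
Total step count: 5. Longest linear sequence: 4 steps (1 → 4 → 7 → 9 → 10, or 5 → 6 → 7 → 9 → 10).

**Three steps most likely to fail**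

Step 5 (new hydrolactonisation; the risk is low selectivity at C3 or simple alkene reduction). The fallback uses known chemistry, sets out from 7 and comes back at 10. CuH-catalysed asymmetric Markovnikov hydroboration of the β-alkylstyrene (CuCl, NaOtBu, the DTBM-SEGPHOS antipode that gives the S product, pinacolborane 3 equiv, toluene, rt) gives 2-[(1S,14S)-1-(2-bromo-3,5-dimethoxyphenyl)-14-hydroxypentadecyl]-4,4,5,5-tetramethyl-1,3,2-dioxaborolane F1. Oxidation with NaBO3·4H2O in THF/H2O proceeds with retention and gives (1S,14S)-1-(2-bromo-3,5-dimethoxyphenyl)pentadecane-1,14-diol F2. Carbonylative lactonisation of this 2-bromobenzylic alcohol (Pd(OAc)2, Xantphos, CO 1 atm, K2CO3, toluene, 100 °C) closes ring B without touching the C3–O bond and gives 10.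

Step 3 (cross-metathesis; the risk is catalyst sequestration by the ortho-bromo benzylidene and homodimer formation). The fallback replaces metathesis by carbonyl olefination, sets out from 4 and 5 and comes back at 7. Ozonolysis of 4 (O3, CH2Cl2, −78 °C; Me2S) gives (13S)-13-hydroxytetradecanal F3. Aldehyde 5 is reduced (NaBH4, MeOH) to (2-bromo-3,5-dimethoxyphenyl)methanol F4, converted with PBr3 into 2-bromo-1-(bromomethyl)-3,5-dimethoxybenzene F5, and taken by Arbuzov reaction with P(OEt)3 (130 °C) to diethyl [(2-bromo-3,5-dimethoxyphenyl)methyl]phosphonate F6. E-selective Horner–Wadsworth–Emmons olefination of F3 with the anion of F6 (NaH 2.2 equiv, THF, 0 °C → rt) gives 7.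

Step 4 (lithiation–carboxylation; the risk is protonation of the aryllithium or butyl addition to the styrene). The fallback replaces the organolithium by palladium-catalysed hydroxycarbonylation, sets out from 7 and comes back at 9: Pd(OAc)2 (3 mol %), Xantphos, CO (5 bar), K2CO3, H2O/1,4-dioxane, 100 °C, then acidification. It gives 9 directly and makes no new compound (F0).

**Further compounds**
F1 | step 5 | 2-[(1S,14S)-1-(2-bromo-3,5-dimethoxyphenyl)-14-hydroxypentadecyl]-4,4,5,5-tetramethyl-1,3,2-dioxaborolane | COc1cc(OC)c(Br)c(c1)[C@H](CCCCCCCCCCCC[C@H](C)O)B1OC(C)(C)C(C)(C)O1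
F2 | step 5 | (1S,14S)-1-(2-bromo-3,5-dimethoxyphenyl)pentadecane-1,14-diol | COc1cc(OC)c(Br)c(c1)[C@H](CCCCCCCCCCCC[C@H](C)O)O
F3 | step 3 | (13S)-13-hydroxytetradecanal | C[C@H](O)CCCCCCCCCCCC=O
F4 | step 3 | (2-bromo-3,5-dimethoxyphenyl)methanol | COc1cc(OC)c(Br)c(CO)c1
F5 | step 3 | 2-bromo-1-(bromomethyl)-3,5-dimethoxybenzene | COc1cc(OC)c(Br)c(CBr)c1
F6 | step 3 | diethyl [(2-bromo-3,5-dimethoxyphenyl)methyl]phosphonate | CCOP(=O)(Cc1cc(OC)cc(OC)c1Br)OCC
F0 | step 4 | none | none
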